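**Plan**

- Retrosynthesis: the two silyl ethers and the isolated cis CH=CH of the 30-membered dilactone (between an oxirane carbon and the CH2 next to the acyloxy CH of the epoxide half) go back to a ring C≡C. This is cut by ring-closing alkyne metathesis to an open-chain bis(prop-1-ynyl) diester.
- Further cuts: both oxazole-4-carboxylate C(=O)–O bonds; the two C(sp2)–C(sp) bonds around the central CH=CH of the all-cis triene (a cis-enediyne built on cis-1,2-dichloroethene); the two C=C bonds of the E,E-diene (Wittig, Horner–Wadsworth–Emmons); the carbinol–CH2 bonds of both gem-dimethyl units (propargylation of one aldehyde).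
- Forward: the chain is joined in the order ester, enediyne, Z,Z,Z-triene, second ester. The oxazole of the triene half (step 15) and the oxirane (step 19) are made on small fragments; the macrocycle closes last (step 29), then semihydrogenation and desilylation.
- Enabling feature: that ring CH=CH is the only C=C that can be stored as C≡C, which alkyne metathesis addresses while ignoring the seven C=C bonds, two oxazoles, two esters and the oxirane.
- Stereochemistry: both allylic carbinols (S) come from (R)-pantolactone. The acyloxy carbinols (S in the epoxide half, R in the triene half) come from allenylboration of one aldehyde with enantiomeric Ipc2B reagents. The methoxy carbon (R) comes from Ipc2B allylation, the cis-oxirane from Sharpless epoxidation with L-(+)-tartrate. Alkene geometry comes from Julia–Kocienski, Wittig and HWE reactions (E) and from zinc and Lindlar reductions (Z).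

Key step: step 29

Assumption: B-allenyl-Ipc2B reagents are taken to attack the same aldehyde face as the B-allyl reagents of the same pinene series (Si face for the series from (+)-α-pinene, written dIpc; Re face for the series from (−)-α-pinene, written lIpc).

**Route**

Step 1
Reactants: 1 (R)-pantolactone
Product: 2 (2R)-3,3-dimethylbutane-1,2,4-triol
Conditions: LiAlH4, THF, 0 °C → reflux; aq. NaOH work-up
Reagents that add atoms: none
Why: Hydride reduction of the lactone to the triol leaves the carbinol stereocentre, the future allylic carbinol of both halves, untouched.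

Step 2
Reactants: 2 triol
Product: 3 [(2R,4R)-2-(4-methoxyphenyl)-5,5-dimethyl-1,3-dioxan-4-yl]methanol
Conditions: 4-MeOC6H4CH(OMe)2, camphorsulfonic acid (cat.), CH2Cl2, rt
Reagents that add atoms: 4-methoxybenzaldehyde dimethyl acetal, COC(OC)c1ccc(OC)cc1
Why: Transacetalisation under thermodynamic control, where arylidene acetals prefer the six-membered 1,3-dioxane (aryl and CH2OH equatorial), so the primary hydroxyl next to the stereocentre stays free.

Step 3
Reactants: 3 dioxane alcohol
Product: 4 (2R,4R)-2-(4-methoxyphenyl)-5,5-dimethyl-1,3-dioxane-4-carbaldehyde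
Conditions: Dess–Martin periodinane, NaHCO3, CH2Cl2, 0 °C → rt
Reagents that add atoms: none
Why: Buffered Dess–Martin oxidation should give the α-alkoxy aldehyde without epimerisation or loss of the acetal.

Step 4
Reactants: 4 aldehyde
Product: 5 (2R,4S)-2-(4-methoxyphenyl)-5,5-dimethyl-4-[(1E)-prop-1-en-1-yl]-1,3-dioxane
Conditions: 5-(ethylsulfonyl)-1-phenyl-1H-tetrazole, KN(SiMe3)2 (added last), DME, −60 °C → rt
Reagents that add atoms: 5-(ethylsulfonyl)-1-phenyl-1H-tetrazole, CCS(=O)(=O)c1nnnn1-c1ccccc1
Why: Julia–Kocienski olefination, in which the potassium counter-ion in DME and the α-branched aldehyde favour the E-propenyl group, while adding the base last limits enolisation of the aldehyde.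

Step 5
Reactants: 5 propenyl dioxane
Product: 6 (3S,4E)-2,2-dimethylhex-4-ene-1,3-diol
Conditions: AcOH/H2O 4:1, 40 °C
Reagents that add atoms: none
Why: Mild acid hydrolysis of the arylidene acetal frees the 1,3-diol without ionising the allylic C–O bond.

Step 6
Reactants: 6 diol
Product: 8 (3S,4E)-3-[(tert-butyldimethylsilyl)oxy]-2,2-dimethyl-1-[(triethylsilyl)oxy]hex-4-ene, via primary triethylsilyl ether 7 (not isolated)
Conditions: Et3SiCl (1.05 equiv), Et3N, DMAP (cat.), CH2Cl2, −20 °C; then 2,6-lutidine, t-BuMe2SiOTf, −78 → 0 °C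
Reagents that add atoms: chlorotriethylsilane, CC[Si](Cl)(CC)CC; tert-butyldimethylsilyl triflate, CC(C)(C)[Si](C)(C)OS(=O)(=O)C(F)(F)F
Why: The silyl chloride selects the primary hydroxyl over the neopentyl allylic secondary one, so the labile triethylsilyl group goes on the primary and the robust tert-butyldimethylsilyl group on the secondary oxygen in one flask.

Step 7
Reactants: 8 bis-silyl ether
Product: 9 (3S,4E)-3-[(tert-butyldimethylsilyl)oxy]-2,2-dimethylhex-4-enal
Conditions: (COCl)2, DMSO, CH2Cl2, −78 → −30 °C; Et3N, −78 °C → rt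
Reagents that add atoms: none
Why: Under Swern conditions a primary triethylsilyl ether is converted directly into the aldehyde (oxidative desilylation through the alkoxysulfonium ion), whereas the secondary tert-butyldimethylsilyl ether is inert and the aldehyde has no α-hydrogen.

Step 8
Reactants: 9 aldehyde
Product: 10 (4R,6S,7E)-6-[(tert-butyldimethylsilyl)oxy]-5,5-dimethylnon-7-en-1-yn-4-ol
Conditions: H2C=C=CHMgBr, lIpc2BOMe [from (−)-α-pinene], Et2O, −78 °C → rt; then 9, −78 °C; HOCH2CH2NH2
Reagents that add atoms: B-allenylbis(isopinocampheyl)borane of the (−)-α-pinene series, C=C=CB([C@H]1C[C@H]2C[C@@H]([C@@H]1C)C2(C)C)[C@H]1C[C@H]2C[C@@H]([C@@H]1C)C2(C)C, made in the flask from allenylmagnesium bromide, C=C=C[Mg]Br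
Why: Asymmetric allenylboration of the Brown type through a cyclic SE2′ transition state gives only the homopropargylic alcohol, and the lIpc ligands should direct attack to the Re face, setting the R carbinol under reagent control over the remote silyloxy centre.

Step 9
Reactants: 9 aldehyde
Product: 11 (4S,6S,7E)-6-[(tert-butyldimethylsilyl)oxy]-5,5-dimethylnon-7-en-1-yn-4-ol
Conditions: H2C=C=CHMgBr, dIpc2BOMe [from (+)-α-pinene], Et2O, −78 °C → rt; then 9, −78 °C; HOCH2CH2NH2
Reagents that add atoms: B-allenylbis(isopinocampheyl)borane of the (+)-α-pinene series, C=C=CB([C@@H]1C[C@@H]2C[C@H]([C@H]1C)C2(C)C)[C@@H]1C[C@@H]2C[C@H]([C@H]1C)C2(C)C, made in the flask from allenylmagnesium bromide, C=C=C[Mg]Br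
Why: The enantiomeric allenylborane should attack the Si face of the same aldehyde and give the S carbinol, the epimer needed for the epoxide half.

Step 10
Reactants: 11 terminal alkyne
Product: 12 (2E,4S,6S)-4-[(tert-butyldimethylsilyl)oxy]-5,5-dimethyldec-2-en-8-yn-6-ol
Conditions: n-BuLi (2.2 equiv), THF, −78 °C; MeI, −78 → 0 °C; H2O
Reagents that add atoms: iodomethane, CI
Why: Alkylation of the alkoxide–acetylide dianion takes place only at the far more nucleophilic acetylide carbon, and keeping the mixture at or below 0 °C should suppress 1,3-migration of the silyl group to the alkoxide.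

Step 11
Reactants: 13 3-(trimethylsilyl)prop-2-ynal
Product: 14 (3R)-1-(trimethylsilyl)hex-5-en-1-yn-3-ol
Conditions: H2C=CHCH2MgBr, lIpc2BOMe [from (−)-α-pinene], Et2O, −78 °C → rt; then 13, −78 °C; HOCH2CH2NH2
Reagents that add atoms: B-allylbis(isopinocampheyl)borane of the (−)-α-pinene series, C=CCB([C@H]1C[C@H]2C[C@@H]([C@@H]1C)C2(C)C)[C@H]1C[C@H]2C[C@@H]([C@@H]1C)C2(C)C, made in the flask from allylmagnesium bromide, C=CC[Mg]Br
Why: Brown allylboration through a chair transition state, in which the lIpc reagent attacks the Re face of the ynal and sets the R carbinol that becomes the methoxy-bearing carbon.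

Step 12
Reactants: 14 propargylic alcohol
Product: 15 [(3R)-3-methoxyhex-5-en-1-yn-1-yl]trimethylsilane
Conditions: Me3OBF4, 1,8-bis(dimethylamino)naphthalene, CH2Cl2, rt
Reagents that add atoms: trimethyloxonium tetrafluoroborate, C[O+](C)C.F[B-](F)(F)F
Why: O-Methylation with the Meerwein salt and a non-nucleophilic base avoids alkoxide conditions that could cleave the alkynyl C–Si bond.

Step 13
Reactants: 15 methyl ether
Product: 17 (3R)-3-methoxy-5-(trimethylsilyl)pent-4-ynoic acid, via aldehyde 16 (not isolated)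
Conditions: O3, CH2Cl2, −78 °C; PPh3, → rt; then NaClO2, NaH2PO4, 2-methylbut-2-ene, t-BuOH/H2O, 0 °C
Reagents that add atoms: ozone, [O-][O+]=O; sodium chlorite, [Na+].[O-]Cl=O
Why: Ozone cleaves the terminal alkene much faster than the silylated alkyne, and Pinnick oxidation of the crude β-methoxy aldehyde should give the acid without β-elimination.

Step 14
Reactants: 17 acid; 18 L-serine methyl ester hydrochloride
Product: 19 methyl N-[(3R)-3-methoxy-5-(trimethylsilyl)pent-4-ynoyl]-L-serinate
Conditions: EDC·HCl, HOBt, i-Pr2NEt, CH2Cl2, 0 °C → rt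
Reagents that add atoms: none
Why: Carbodiimide amide coupling in which the amine outcompetes the serine hydroxyl.

Step 15
Reactants: 19 hydroxy amide
Product: 21 methyl 2-[(2R)-2-methoxy-4-(trimethylsilyl)but-3-yn-1-yl]-1,3-oxazole-4-carboxylate, via oxazoline 20 (not isolated)
Conditions: (MeOCH2CH2)2NSF3, CH2Cl2, −20 °C; then BrCCl3, DBU, 0 °C → rt
Reagents that add atoms: none
Why: Cyclodehydration of the β-hydroxy amide to the oxazoline and bromination–dehydrobromination in the same flask give the oxazole, erasing the serine stereocentre and leaving the methoxy centre untouched.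

Step 16
Reactants: 21 oxazole ester
Product: 22 2-[(2R)-2-methoxybut-3-yn-1-yl]-1,3-oxazole-4-carboxylic acid
Conditions: LiOH, THF/MeOH/H2O, 0 °C → rt; then 1 M HCl to pH 3
Reagents that add atoms: lithium hydroxide, [Li+].[OH-]
Why: Hydroxide saponifies the methyl ester and cleaves the alkynyl C–Si bond in one operation, giving the acid with a free terminal alkyne.

Step 17
Reactants: 23 ethyl (2Z)-3-iodoprop-2-enoate
Product: 24 ethyl (2Z)-hex-2-en-4-ynoate
Conditions: propyne (excess), PdCl2(PPh3)2 (cat.), CuI (cat.), i-Pr2NH, THF, −20 °C → rt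
Reagents that add atoms: propyne, CC#C
Why: Sonogashira coupling of the β-iodoacrylate proceeds with retention of the Z geometry at low temperature.

Step 18
Reactants: 24 enynoate
Product: 25 (2Z)-hex-2-en-4-yn-1-ol
Conditions: i-Bu2AlH, CH2Cl2, −78 °C; aq. potassium sodium tartrate
Reagents that add atoms: none
Why: 1,2-Reduction of the conjugated ester to the allylic alcohol leaves the enyne and its geometry intact.

Step 19
Reactants: 25 Z-enynol
Product: 26 [(2S,3R)-3-(prop-1-yn-1-yl)oxiran-2-yl]methanol
Conditions: Ti(Oi-Pr)4 (cat.), L-(+)-diethyl tartrate (cat.), t-BuOOH, 4 Å molecular sieves, CH2Cl2, −20 °C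
Reagents that add atoms: tert-butyl hydroperoxide, CC(C)(C)OO
Why: Sharpless asymmetric epoxidation, in which the titanium tartrate complex binds the allylic alcohol and L-(+)-tartrate delivers oxygen to the face that gives the (2S,3R) cis-epoxide; the alkyne is inert and any minor enantiomer becomes a separable diastereomer after step 28.

Step 20
Reactants: 26 epoxy alcohol
Product: 28 (2E)-3-[(2S,3R)-3-(prop-1-yn-1-yl)oxiran-2-yl]prop-2-enal, via cis-epoxy aldehyde 27 (not isolated)
Conditions: Dess–Martin periodinane, NaHCO3, CH2Cl2, 0 °C; then Ph3P=CHCHO, rt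
Reagents that add atoms: (triphenylphosphoranylidene)acetaldehyde, O=CC=P(c1ccccc1)(c1ccccc1)c1ccccc1
Why: Oxidation followed in the same flask by Wittig reaction with the stabilised formyl ylide gives the E-enal without isolating the volatile, epimerisable cis-epoxy aldehyde.

Step 21
Reactants: 29 methyl 2-(chloromethyl)-1,3-oxazole-4-carboxylate
Product: 30 methyl 2-[(diethoxyphosphoryl)methyl]-1,3-oxazole-4-carboxylate
Conditions: P(OEt)3, neat, 130 °C
Reagents that add atoms: triethyl phosphite, CCOP(OCC)OCC
Why: Michaelis–Arbuzov reaction of the activated heteroaryl-methyl chloride.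

Step 22
Reactants: 30 phosphonate; 28 epoxy enal
Product: 31 methyl 2-{(1E,3E)-4-[(2S,3R)-3-(prop-1-yn-1-yl)oxiran-2-yl]buta-1,3-dien-1-yl}-1,3-oxazole-4-carboxylate
Conditions: LiN(SiMe3)2, THF, −78 °C; then 28, −78 → 0 °C
Reagents that add atoms: none
Why: Horner–Wadsworth–Emmons reaction of the oxazole-stabilised phosphonate anion gives the new C=C with E geometry, and the oxirane tolerates the cold, non-nucleophilic base.

Step 23
Reactants: 31 dienyl oxazole ester
Product: 32 2-{(1E,3E)-4-[(2S,3R)-3-(prop-1-yn-1-yl)oxiran-2-yl]buta-1,3-dien-1-yl}-1,3-oxazole-4-carboxylic acid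
Conditions: LiOH, THF/H2O, 0 °C; aq. NaH2PO4 to pH 4–5
Reagents that add atoms: lithium hydroxide, [Li+].[OH-]
Why: Cold saponification leaves the base-stable oxirane intact, and buffered acidification avoids acid-induced opening of the dienyl oxirane.

Step 24
Reactants: 22 oxazole acid; 12 but-2-ynyl carbinol
Product: 33 (2E,4S,6S)-4-[(tert-butyldimethylsilyl)oxy]-5,5-dimethyldec-2-en-8-yn-6-yl 2-[(2R)-2-methoxybut-3-yn-1-yl]-1,3-oxazole-4-carboxylate
Conditions: 2,4,6-Cl3C6H2COCl, Et3N, DMAP, toluene, rt
Reagents that add atoms: none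
Why: Yamaguchi esterification acylates the hindered secondary alcohol with retention at the carbinol carbon.

Step 25
Reactants: 33 alkynyl ester
Product: 34 the same ester with a (Z)-2-chlorovinyl group on the former terminal alkyne carbon (acid part: 2-[(2R,5Z)-6-chloro-2-methoxyhex-5-en-3-yn-1-yl]oxazole-4-carboxylate)
Conditions: (Z)-ClCH=CHCl (excess), Pd(PPh3)4 (cat.), CuI (cat.), n-BuNH2, Et2O, rt, degassed
Reagents that add atoms: (Z)-1,2-dichloroethene, Cl/C=C\Cl
Why: Sonogashira coupling with excess cis-dichloroethene stops after one C–Cl bond and retains the Z geometry, the internal but-2-ynyl group being a spectator.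

Step 26
Reactants: 34 chloroenyne; 10 terminal alkyne carbinol
Product: 35 Z-enediyne hydroxy ester (Cl of 34 replaced by the alkynyl terminus of 10)
Conditions: Pd(PPh3)4 (cat.), CuI (cat.), n-BuNH2, toluene, rt, degassed
Reagents that add atoms: none
Why: A second Sonogashira coupling at the vinylic C–Cl bond of the activated chloroenyne, again with retention, gives the cis-enediyne and tolerates the free hydroxyl.

Step 27
Reactants: 35 enediyne
Product: 36 Z,Z,Z-triene hydroxy ester
Conditions: Zn dust activated with Cu(OAc)2 and AgNO3, MeOH/H2O/THF, rt, dark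
Reagents that add atoms: none
Why: Activated zinc reduces only triple bonds conjugated to C=C, with cis delivery of hydrogen from the protic solvent, so both enediyne alkynes become Z-alkenes while the isolated but-2-ynyl group and the E-propenyl groups remain.

Step 28
Reactants: 36 triene alcohol; 32 oxirane acid
Product: 37 open-chain bis(prop-1-ynyl) diester, bis-TBS ether
Conditions: 2,4,6-Cl3C6H2COCl, Et3N, DMAP, toluene, rt, dark
Reagents that add atoms: none
Why: Yamaguchi esterification at room temperature activates the acid under basic conditions that spare the acid-labile dienyl oxirane and the thermally labile triene, with retention at the carbinol carbon.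

Step 29
Reactants: 37 open-chain bis(prop-1-ynyl) diester
Product: 38 30-membered cycloalkyne, bis-TBS ether
Conditions: Mo(≡CC6H4-4-OMe)(OSiPh3)3 (15 mol %), powdered 5 Å molecular sieves, toluene, 1 mM, rt, dark
Reagents that add atoms: none
Why: The alkylidyne adds to one methyl-capped alkyne by [2+2] cycloaddition, the molybdacyclobutadiene cycloreverts to a chain-bound alkylidyne with loss of but-2-yne (trapped by the sieves), and the same two events on the second alkyne form the ring C≡C between the oxiranyl alkyne carbon and the propargylic CH2 carbon. The closest known reaction type is ring-closing alkyne metathesis of bis(prop-1-ynyl) substrates to macrocyclic cycloalkynes with triarylsilanolate molybdenum alkylidynes. The 30-membered ring closes end to end by joining the two alkyne termini of the open chain, a strain-free large-ring closure. No stereocentre is formed and the seven existing ones are not touched. The step needs chemoselectivity for C≡C over seven C=C bonds, two oxazoles, two esters and the oxirane, which the silanolate-ligated alkylidyne should provide because it does not engage alkenes and is only weakly Lewis acidic. It also needs ring closure to outrun oligomerisation, which millimolar dilution and removal of but-2-yne secure, with initiation expected at the unhindered but-2-ynyl terminus.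

Step 30
Reactants: 38 cycloalkyne
Product: 39 bis-TBS ether of the target
Conditions: H2 (1 atm), Pd/CaCO3 poisoned with Pb(OAc)2 (Lindlar catalyst), quinoline, EtOAc, rt, uptake monitored
Reagents that add atoms: none
Why: Syn addition of hydrogen on the poisoned palladium surface converts the ring alkyne into the cis-alkene, alkynyl oxiranes being known to give cis-vinyl oxiranes under these conditions, and quinoline with close monitoring should spare the polyene.

Step 31
Reactants: 39 bis-silyl ether
Product: 40 target CNP0284709.4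
Conditions: HF·pyridine, pyridine, THF, 0 °C → rt
Reagents that add atoms: none
Why: Pyridine-buffered fluoride cleaves both secondary silyl ethers without the basic conditions that would invite 1,3-acyl migration and should be mild enough for the vinyl oxirane.

**Compound list**

1 | (R)-pantolactone | CC1(C)COC(=O)[C@@H]1O | starting material
2 | (2R)-3,3-dimethylbutane-1,2,4-triol | OC[C@H](O)C(C)(C)CO | intermediate
3 | [(2R,4R)-2-(4-methoxyphenyl)-5,5-dimethyl-1,3-dioxan-4-yl]methanol | OC[C@@H]1O[C@H](c2ccc(OC)cc2)OCC1(C)C | intermediate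
4 | (2R,4R)-2-(4-methoxyphenyl)-5,5-dimethyl-1,3-dioxane-4-carbaldehyde | O=C[C@@H]1O[C@H](c2ccc(OC)cc2)OCC1(C)C | intermediate
5 | (2R,4S)-2-(4-methoxyphenyl)-5,5-dimethyl-4-[(1E)-prop-1-en-1-yl]-1,3-dioxane | C/C=C/[C@@H]1O[C@H](c2ccc(OC)cc2)OCC1(C)C | intermediate
6 | (3S,4E)-2,2-dimethylhex-4-ene-1,3-diol | C/C=C/[C@H](O)C(C)(C)CO | intermediate
7 | (3S,4E)-2,2-dimethyl-1-[(triethylsilyl)oxy]hex-4-en-3-ol | C/C=C/[C@H](O)C(C)(C)CO[Si](CC)(CC)CC | intermediate
8 | (3S,4E)-3-[(tert-butyldimethylsilyl)oxy]-2,2-dimethyl-1-[(triethylsilyl)oxy]hex-4-ene | C/C=C/[C@H](O[Si](C)(C)C(C)(C)C)C(C)(C)CO[Si](CC)(CC)CC | intermediate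
9 | (3S,4E)-3-[(tert-butyldimethylsilyl)oxy]-2,2-dimethylhex-4-enal | C/C=C/[C@H](O[Si](C)(C)C(C)(C)C)C(C)(C)C=O | intermediate
10 | (4R,6S,7E)-6-[(tert-butyldimethylsilyl)oxy]-5,5-dimethylnon-7-en-1-yn-4-ol | C/C=C/[C@H](O[Si](C)(C)C(C)(C)C)C(C)(C)[C@H](O)CC#C | intermediate
11 | (4S,6S,7E)-6-[(tert-butyldimethylsilyl)oxy]-5,5-dimethylnon-7-en-1-yn-4-ol | C/C=C/[C@H](O[Si](C)(C)C(C)(C)C)C(C)(C)[C@@H](O)CC#C | intermediate
12 | (2E,4S,6S)-4-[(tert-butyldimethylsilyl)oxy]-5,5-dimethyldec-2-en-8-yn-6-ol | C/C=C/[C@H](O[Si](C)(C)C(C)(C)C)C(C)(C)[C@@H](O)CC#CC | intermediate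
13 | 3-(trimethylsilyl)prop-2-ynal | C[Si](C)(C)C#CC=O | starting material
14 | (3R)-1-(trimethylsilyl)hex-5-en-1-yn-3-ol | C=CC[C@@H](O)C#C[Si](C)(C)C | intermediate
15 | [(3R)-3-methoxyhex-5-en-1-yn-1-yl]trimethylsilane | C=CC[C@@H](OC)C#C[Si](C)(C)C | intermediate
16 | (3R)-3-methoxy-5-(trimethylsilyl)pent-4-ynal | O=CC[C@@H](OC)C#C[Si](C)(C)C | intermediate
17 | (3R)-3-methoxy-5-(trimethylsilyl)pent-4-ynoic acid | OC(=O)C[C@@H](OC)C#C[Si](C)(C)C | intermediate
18 | L-serine methyl ester hydrochloride | Cl.N[C@@H](CO)C(=O)OC | starting material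
19 | methyl N-[(3R)-3-methoxy-5-(trimethylsilyl)pent-4-ynoyl]-L-serinate | COC(=O)[C@H](CO)NC(=O)C[C@@H](OC)C#C[Si](C)(C)C | intermediate
20 | methyl (4S)-2-[(2R)-2-methoxy-4-(trimethylsilyl)but-3-yn-1-yl]-4,5-dihydro-1,3-oxazole-4-carboxylate | COC(=O)[C@@H]1COC(C[C@@H](OC)C#C[Si](C)(C)C)=N1 | intermediate
21 | methyl 2-[(2R)-2-methoxy-4-(trimethylsilyl)but-3-yn-1-yl]-1,3-oxazole-4-carboxylate | COC(=O)c1coc(C[C@@H](OC)C#C[Si](C)(C)C)n1 | intermediate
22 | 2-[(2R)-2-methoxybut-3-yn-1-yl]-1,3-oxazole-4-carboxylic acid | OC(=O)c1coc(C[C@@H](OC)C#C)n1 | intermediate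
23 | ethyl (2Z)-3-iodoprop-2-enoate | CCOC(=O)/C=C\I | starting material
24 | ethyl (2Z)-hex-2-en-4-ynoate | CCOC(=O)/C=C\C#CC | intermediate
25 | (2Z)-hex-2-en-4-yn-1-ol | OC/C=C\C#CC | intermediate
26 | [(2S,3R)-3-(prop-1-yn-1-yl)oxiran-2-yl]methanol | CC#C[C@H]1O[C@H]1CO | intermediate
27 | (2R,3R)-3-(prop-1-yn-1-yl)oxirane-2-carbaldehyde (cis) | CC#C[C@H]1O[C@H]1C=O | intermediate
28 | (2E)-3-[(2S,3R)-3-(prop-1-yn-1-yl)oxiran-2-yl]prop-2-enal | CC#C[C@H]1O[C@H]1/C=C/C=O | intermediate
29 | methyl 2-(chloromethyl)-1,3-oxazole-4-carboxylate | COC(=O)c1coc(CCl)n1 | starting material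
30 | methyl 2-[(diethoxyphosphoryl)methyl]-1,3-oxazole-4-carboxylate | CCOP(=O)(OCC)Cc1nc(co1)C(=O)OC | intermediate
31 | methyl 2-{(1E,3E)-4-[(2S,3R)-3-(prop-1-yn-1-yl)oxiran-2-yl]buta-1,3-dien-1-yl}-1,3-oxazole-4-carboxylate | CC#C[C@H]1O[C@H]1/C=C/C=C/c1nc(co1)C(=O)OC | intermediate
32 | 2-{(1E,3E)-4-[(2S,3R)-3-(prop-1-yn-1-yl)oxiran-2-yl]buta-1,3-dien-1-yl}-1,3-oxazole-4-carboxylic acid | CC#C[C@H]1O[C@H]1/C=C/C=C/c1nc(co1)C(=O)O | intermediate
33 | ester of acid 22 with carbinol 12 | C#C[C@H](OC)Cc1nc(co1)C(=O)O[C@@H](CC#CC)C(C)(C)[C@@H](O[Si](C)(C)C(C)(C)C)/C=C/C | intermediate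
34 | (Z)-chloroenyne ester (33 with a cis-2-chlorovinyl group on the alkyne terminus) | Cl/C=C\C#C[C@H](OC)Cc1nc(co1)C(=O)O[C@@H](CC#CC)C(C)(C)[C@@H](O[Si](C)(C)C(C)(C)C)/C=C/C | intermediate
35 | Z-enediyne hydroxy ester | O[C@@H](C(C)(C)[C@@H](O[Si](C)(C)C(C)(C)C)/C=C/C)CC#C/C=C\C#C[C@H](OC)Cc1nc(co1)C(=O)O[C@@H](CC#CC)C(C)(C)[C@@H](O[Si](C)(C)C(C)(C)C)/C=C/C | intermediate
36 | Z,Z,Z-triene hydroxy ester | O[C@@H](C(C)(C)[C@@H](O[Si](C)(C)C(C)(C)C)/C=C/C)C\C=C/C=C\C=C/[C@H](OC)Cc1nc(co1)C(=O)O[C@@H](CC#CC)C(C)(C)[C@@H](O[Si](C)(C)C(C)(C)C)/C=C/C | intermediate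
37 | open-chain bis(prop-1-ynyl) diester, bis-TBS ether | CC#C[C@H]2O[C@H]2/C=C/C=C/c2nc(co2)C(=O)O[C@@H](C(C)(C)[C@@H](O[Si](C)(C)C(C)(C)C)/C=C/C)C\C=C/C=C\C=C/[C@H](OC)Cc2nc(co2)C(=O)O[C@@H](CC#CC)C(C)(C)[C@@H](O[Si](C)(C)C(C)(C)C)/C=C/C | intermediate
38 | 30-membered cycloalkyne, bis-TBS ether | C/C=C/[C@H](O[Si](C)(C)C(C)(C)C)C(C)(C)[C@@H]1CC#C[C@H]2O[C@H]2/C=C/C=C/c2nc(co2)C(=O)O[C@@H](C(C)(C)[C@@H](O[Si](C)(C)C(C)(C)C)/C=C/C)C\C=C/C=C\C=C/[C@H](OC)Cc2nc(co2)C(=O)O1 | intermediate
39 | bis-TBS ether of the target (ring alkyne of 38 as cis-alkene) | C/C=C/[C@H](O[Si](C)(C)C(C)(C)C)C(C)(C)[C@@H]1C/C=C\[C@H]2O[C@H]2/C=C/C=C/c2nc(co2)C(=O)O[C@@H](C(C)(C)[C@@H](O[Si](C)(C)C(C)(C)C)/C=C/C)C\C=C/C=C\C=C/[C@H](OC)Cc2nc(co2)C(=O)O1 | intermediate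
40 | CNP0284709.4 | C/C=C/[C@H](O)C(C)(C)[C@@H]1C/C=C\[C@H]2O[C@H]2/C=C/C=C/c2nc(co2)C(=O)O[C@@H](C(C)(C)[C@@H](O)/C=C/C)C\C=C/C=C\C=C/[C@H](OC)Cc2nc(co2)C(=O)O1 | target

**Step count and risks**

Total: 31 steps. Longest linear sequence: 17 steps (steps 1–7, 9, 10, 24–31).

Steps most likely to fail:

1. Step 29 (ring-closing alkyne metathesis). Intermolecular metathesis to oligomers or cyclic dimers may outrun ring closure, or the catalyst may be slowed at the hindered oxiranyl alkyne or by the oxazole nitrogens. Fallback: form the same C≡C bond intermolecularly and close the ring by lactonisation. It sets out from 36 and 31. Alkyne cross-metathesis with the same molybdenum alkylidyne (31 in excess, 5 Å sieves, toluene, rt, concentrated) should give the open-chain hydroxy methyl ester F1. LiOH in THF/H2O at 0 °C should cleave the methyl ester faster than the neopentyl-type secondary oxazole ester and give the seco acid F2. Yamaguchi macrolactonisation (2,4,6-Cl3C6H2COCl, Et3N, then DMAP, toluene, high dilution, rt) comes back to the route at 38.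

2. Step 28 (esterification with the oxirane acid). Acylation of the hindered carbinol may be slow enough for the activated dienyl oxirane acid to decompose by ring opening, or for the Z,Z,Z-triene to isomerise. Fallback: carry the robust oxazole phosphonate through the esterification and build the diene afterwards. It sets out from 30, which LiOH converts into the phosphonate acid F3. Esterification of 36 with it (EDC·HCl, DMAP, CH2Cl2, rt) gives the phosphonate ester F4. Horner–Wadsworth–Emmons reaction of F4 with enal 28 (LiCl, DBU, MeCN, 0 °C) comes back to the route at 37.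

3. Step 9 (and its mirror image, step 8). Facial selectivity may be insufficient in the mismatched pairing of reagent and substrate, or addition to the α-quaternary aldehyde may be sluggish. Fallback: give up reagent control. It sets out from 9. Barbier propargylation (propargyl bromide, Zn dust, THF/aq. NH4Cl) should give both carbinol epimers, which are separated by chromatography; both are needed in equal amounts, so nothing is discarded. Configuration is assigned from the 13C shifts of the acetonides of the derived 1,3-diols. The fallback comes back to the route at 10 and 11, and no compound outside the list arises (F0).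

**Further compounds**

F1 | step 29 | open-chain hydroxy methyl ester from cross-metathesis of 36 with 31 | O[C@@H](C(C)(C)[C@@H](O[Si](C)(C)C(C)(C)C)/C=C/C)C\C=C/C=C\C=C/[C@H](OC)Cc1nc(co1)C(=O)O[C@@H](CC#C[C@H]2O[C@H]2/C=C/C=C/c2nc(co2)C(=O)OC)C(C)(C)[C@@H](O[Si](C)(C)C(C)(C)C)/C=C/C
F2 | step 29 | seco acid (methyl ester of F1 as free acid) | O[C@@H](C(C)(C)[C@@H](O[Si](C)(C)C(C)(C)C)/C=C/C)C\C=C/C=C\C=C/[C@H](OC)Cc1nc(co1)C(=O)O[C@@H](CC#C[C@H]2O[C@H]2/C=C/C=C/c2nc(co2)C(=O)O)C(C)(C)[C@@H](O[Si](C)(C)C(C)(C)C)/C=C/C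
F3 | step 28 | 2-[(diethoxyphosphoryl)methyl]-1,3-oxazole-4-carboxylic acid | CCOP(=O)(OCC)Cc1nc(co1)C(=O)O
F4 | step 28 | phosphonate ester of 36 with F3 | CCOP(=O)(OCC)Cc1nc(co1)C(=O)O[C@@H](C(C)(C)[C@@H](O[Si](C)(C)C(C)(C)C)/C=C/C)C\C=C/C=C\C=C/[C@H](OC)Cc1nc(co1)C(=O)O[C@@H](CC#CC)C(C)(C)[C@@H](O[Si](C)(C)C(C)(C)C)/C=C/C
F0 | step 9 | none | none
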